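**Retrosynthetic overview**

- The target is a normal labd-8(17)-ene: rings A and B carry CH3 on C4 and C10, the one-carbon unit C17 on C8 and the side chain on C9. This is the head-to-tail pattern of a folded polyprenoid, so C4–C5 and C9–C10 are the bonds to make.
- Both bonds form in one cationic cascade from an open-chain (3S,4S)-epoxide whose C8 bears CH2SiMe3. Ring A closes first (C4–C5), then ring B (C9–C10), and loss of silicon leaves C8=C17.
- After the cascade the C3 hydroxyl is removed (Barton–McCombie), C15 and C18 are oxidised to acids, both are esterified, and only the unhindered C15 ester is hydrolysed.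
- The polyene is cut at C5–C6 (B-alkyl Suzuki–Miyaura coupling). The west vinyl iodide (C1–C5, C10, C18–C20) comes from 4-pentyn-1-ol by carboalumination, Wittig reaction and Sharpless epoxidation. The east diene (C6–C9, C11–C17) comes from (S)-citronellol, which supplies C13, by ozonolysis to the C9 aldehyde and an E-selective Wittig reaction that places CH2SiMe3 on C8.

Key step: step 15

Remark on the chemistry: labdane numbering is used throughout (C17 = methylene carbon on C8, C18 = 4α carbon, C19 = 4β methyl, C20 = methyl on C10); the target is the 18-methyl ester of (13S)-labd-8(17)-ene-15,18-dioic acid in the normal 5α-H, 9α-H, 10β-CH3 series.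

**Route**

Step 1
Reactants: 1 4-pentyn-1-ol
Product: 3 (4E)-5-iodo-4-methylpent-4-en-1-ol, via alkenylalane 2 (not isolated)
Conditions: Me3Al (3 equiv), Cp2ZrCl2 (0.25 equiv), CH2Cl2, 0 °C to rt; then I2, THF, −30 to 0 °C
Reagents that add atoms: trimethylaluminium C[Al](C)C; iodine II
Why: Negishi zirconium-catalysed carboalumination adds CH3 and Al syn across the terminal alkyne with Al on the terminal carbon, and iodinolysis with retention should give the E vinyl iodide that later fixes the E geometry of C5=C10.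

Step 2
Reactants: 3 (4E)-5-iodo-4-methylpent-4-en-1-ol
Product: 4 (4E)-5-iodo-4-methylpent-4-enal
Conditions: Dess–Martin periodinane, CH2Cl2, 0 °C to rt
Reagents that add atoms: none
Why: Dess–Martin oxidation of a primary alcohol stops at the aldehyde and leaves the vinyl iodide untouched.

Step 3
Reactants: 4 (4E)-5-iodo-4-methylpent-4-enal
Product: 5 ethyl (2E,6E)-7-iodo-2,6-dimethylhepta-2,6-dienoate
Conditions: Ph3P=C(CH3)CO2Et, CH2Cl2, rt
Reagents that add atoms: ethyl 2-(triphenylphosphoranylidene)propanoate CCOC(=O)C(C)=P(c1ccccc1)(c1ccccc1)c1ccccc1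
Why: Wittig olefination with an α-methyl ester-stabilised ylide should give the E enoate (ester trans to the chain), which places the future C18 trans to C2.

Step 4
Reactants: 5 ethyl (2E,6E)-7-iodo-2,6-dimethylhepta-2,6-dienoate
Product: 6 (2E,6E)-7-iodo-2,6-dimethylhepta-2,6-dien-1-ol
Conditions: iBu2AlH (2.2 equiv), CH2Cl2, −78 °C
Reagents that add atoms: none
Why: 1,2-Reduction of the α,β-unsaturated ester by iBu2AlH gives the allylic alcohol and does not touch the vinyl iodide at −78 °C.

Step 5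
Reactants: 6 (2E,6E)-7-iodo-2,6-dimethylhepta-2,6-dien-1-ol
Product: 7 [(2S,3S)-3-[(3E)-4-iodo-3-methylbut-3-en-1-yl]-2-methyloxiran-2-yl]methanol
Conditions: Ti(OiPr)4 (10 mol %), L-(+)-diethyl tartrate (12 mol %), tBuOOH, 4 Å molecular sieves, CH2Cl2, −20 °C
Reagents that add atoms: tert-butyl hydroperoxide CC(C)(C)OO
Why: In the Katsuki–Sharpless asymmetric epoxidation the allylic hydroxyl directs the titanium tartrate peroxide to the C3=C4 alkene only, and L-(+)-tartrate should deliver oxygen to the face that gives the (2S,3S)-epoxide (C3 S and C4 S in labdane numbering).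

Step 6
Reactants: 7 [(2S,3S)-3-[(3E)-4-iodo-3-methylbut-3-en-1-yl]-2-methyloxiran-2-yl]methanol
Product: 8 tert-butyl{[(2S,3S)-3-[(3E)-4-iodo-3-methylbut-3-en-1-yl]-2-methyloxiran-2-yl]methoxy}diphenylsilane (west fragment)
Conditions: tBuPh2SiCl, imidazole, DMF, 0 °C to rt
Reagents that add atoms: tert-butyl(chloro)diphenylsilane CC(C)(C)[Si](Cl)(c1ccccc1)c1ccccc1
Why: Imidazole-promoted silylation of the primary alcohol gives a bulky, weakly basic ether that should not chelate the Lewis acid in step 15.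

Step 7
Reactants: 9 (ethoxycarbonylmethylene)triphenylphosphorane (2 equiv); 10 (iodomethyl)trimethylsilane
Product: 12 ethyl 3-(trimethylsilyl)-2-(triphenyl-λ5-phosphanylidene)propanoate, via phosphonium iodide 11 (not isolated)
Conditions: toluene, 90 °C; the phosphonium iodide of 9 is filtered off
Reagents that add atoms: none
Why: C-Alkylation of the stabilised ylide by the α-silyl iodide followed by transylidation with the second equivalent of 9 (alkylation of a phosphorus ylide) should give the α-substituted ylide.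

Step 8
Reactants: 13 (S)-citronellol
Product: 14 tert-butyl{[(3S)-3,7-dimethyloct-6-en-1-yl]oxy}dimethylsilane
Conditions: tBuMe2SiCl, imidazole, DMF, rt
Reagents that add atoms: tert-butyl(chloro)dimethylsilane CC(C)(C)[Si](C)(C)Cl
Why: Imidazole-promoted silylation protects the C15 hydroxyl and leaves the C13 stereocentre untouched.

Step 9
Reactants: 14 tert-butyl{[(3S)-3,7-dimethyloct-6-en-1-yl]oxy}dimethylsilane
Product: 16 (4S)-6-[(tert-butyldimethylsilyl)oxy]-4-methylhexanal, via ozonide 15 (not isolated)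
Conditions: O3, CH2Cl2, −78 °C; then PPh3, −78 °C to rt
Reagents that add atoms: ozone [O-][O+]=O
Why: Ozonolysis with reductive work-up cleaves the trisubstituted alkene to the aldehyde whose carbonyl carbon is C9, and the C13 stereocentre, γ to the carbonyl, cannot epimerise.

Step 10
Reactants: 16 (4S)-6-[(tert-butyldimethylsilyl)oxy]-4-methylhexanal; 12 ethyl 3-(trimethylsilyl)-2-(triphenyl-λ5-phosphanylidene)propanoate
Product: 17 ethyl (2Z,6S)-8-[(tert-butyldimethylsilyl)oxy]-6-methyl-2-[(trimethylsilyl)methyl]oct-2-enoate (ester carbon trans to the alkyl chain)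
Conditions: toluene, 80 °C
Reagents that add atoms: none
Why: Wittig olefination with an α-substituted ester-stabilised ylide should favour the isomer with the ester trans to the alkyl chain, which puts CH2SiMe3 cis to C11 and C7 trans to C11, and a minor geometric isomer would be removed by chromatography at this stage.

Step 11
Reactants: 17 ethyl (2Z,6S)-8-[(tert-butyldimethylsilyl)oxy]-6-methyl-2-[(trimethylsilyl)methyl]oct-2-enoate
Product: 18 (2Z,6S)-8-[(tert-butyldimethylsilyl)oxy]-6-methyl-2-[(trimethylsilyl)methyl]oct-2-en-1-ol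
Conditions: iBu2AlH (2.2 equiv), CH2Cl2, −78 °C
Reagents that add atoms: none
Why: 1,2-Reduction of the enoate by iBu2AlH gives the allylic alcohol without acid or fluoride, so the allylsilane and the silyl ether survive.

Step 12
Reactants: 18 (2Z,6S)-8-[(tert-butyldimethylsilyl)oxy]-6-methyl-2-[(trimethylsilyl)methyl]oct-2-en-1-ol
Product: 19 (2Z,6S)-8-[(tert-butyldimethylsilyl)oxy]-6-methyl-2-[(trimethylsilyl)methyl]oct-2-enal
Conditions: MnO2, CH2Cl2, rt
Reagents that add atoms: none
Why: MnO2 oxidises the allylic alcohol selectively to the enal under neutral conditions that spare the allylsilane and keep the alkene geometry.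

Step 13
Reactants: 19 (2Z,6S)-8-[(tert-butyldimethylsilyl)oxy]-6-methyl-2-[(trimethylsilyl)methyl]oct-2-enal
Product: 20 tert-butyldimethyl{[(3S,6Z)-3-methyl-7-[(trimethylsilyl)methyl]nona-6,8-dien-1-yl]oxy}silane (east fragment)
Conditions: Ph3PCH3Br, KOtBu, THF, 0 °C; then 19, 0 °C to rt
Reagents that add atoms: methyltriphenylphosphonium bromide C[P+](c1ccccc1)(c1ccccc1)c1ccccc1.[Br-]
Why: Wittig methylenation of the enal gives the 2-(silylmethyl)-1,3-diene whose terminal vinyl group supplies C6 and C7, without change at the trisubstituted alkene.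

Step 14
Reactants: 20 tert-butyldimethyl{[(3S,6Z)-3-methyl-7-[(trimethylsilyl)methyl]nona-6,8-dien-1-yl]oxy}silane; 8 tert-butyl{[(2S,3S)-3-[(3E)-4-iodo-3-methylbut-3-en-1-yl]-2-methyloxiran-2-yl]methoxy}diphenylsilane
Product: 22 tert-butyl{[(2S,3S)-3-[(3E,7Z,11S)-13-[(tert-butyldimethylsilyl)oxy]-3,11-dimethyl-7-[(trimethylsilyl)methyl]trideca-3,7-dien-1-yl]-2-methyloxiran-2-yl]methoxy}diphenylsilane (cyclisation precursor), via alkylborane 21 (not isolated)
Conditions: 9-BBN (1.2 equiv), THF, 0 °C to rt; then 8, PdCl2(dppf) (5 mol %), AsPh3, Cs2CO3, DMF/H2O, rt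
Reagents that add atoms: none
Why: 9-BBN should add only to the unhindered terminal vinyl group with boron on C6 (anti-Markovnikov hydroboration), and the B-alkyl Suzuki–Miyaura coupling joins C6 to C5 of the vinyl iodide with retention of the E geometry under mild aqueous base that the epoxide, the silyl ethers and the allylsilane tolerate.

Step 15
Reactants: 22 tert-butyl{[(2S,3S)-3-[(3E,7Z,11S)-13-[(tert-butyldimethylsilyl)oxy]-3,11-dimethyl-7-[(trimethylsilyl)methyl]trideca-3,7-dien-1-yl]-2-methyloxiran-2-yl]methoxy}diphenylsilane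
Product: 23 (13S)-15-[(tert-butyldimethylsilyl)oxy]-18-[(tert-butyldiphenylsilyl)oxy]labd-8(17)-en-3β-ol
Conditions: MeAlCl2 (1.5 equiv), CH2Cl2, −94 to −78 °C; then Et3N, MeOH/H2O
Reagents that add atoms: none
Why: MeAlCl2 binds the epoxide oxygen and the C5=C10 π bond attacks the tertiary C4 anti to the breaking C4–O bond (inversion at C4, C3–O untouched), the C10 cation so formed is taken by C9 of the allylsilane, and the β-silyl cation at C8 loses Me3Si to give only the C8=C17 methylene. The closest known reaction type is the Lewis-acid-promoted epoxy-polyene bicyclisation terminated by an allylsilane, here with the less common oxygen-bearing carbon on the epoxide. Ring A closes 6-endo at the C5=C10 alkene through a chair with the C3–O bond equatorial, and ring B closes 6-endo at the C8=C9 alkene through a second chair. C3 keeps its S configuration (3β-OH) and fixes the absolute sense, C4 receives the E-CH2OSi group as the equatorial 4α substituent because of the anti opening, C5 and C10 come out trans (5α-H, 10β-CH3) from anti addition across the E alkene, and C9 carries C11 equatorial (9α-H) because C7 and C11 are trans on the allylsilane. The step needs opening at C4 and not at C3, and completion of the cascade instead of proton loss after ring A; the tertiary C4, the bulky non-chelating tBuPh2Si ether, the low temperature and the high nucleophilicity of the allylsilane should secure this.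

Step 16
Reactants: 23 (13S)-15-[(tert-butyldimethylsilyl)oxy]-18-[(tert-butyldiphenylsilyl)oxy]labd-8(17)-en-3β-ol
Product: 24 O-[(13S)-15-[(tert-butyldimethylsilyl)oxy]-18-[(tert-butyldiphenylsilyl)oxy]labd-8(17)-en-3β-yl] 1H-imidazole-1-carbothioate
Conditions: 1,1′-thiocarbonyldiimidazole (3 equiv), DMAP (cat.), ClCH2CH2Cl, 80 °C
Reagents that add atoms: 1,1′-thiocarbonyldiimidazole S=C(n1ccnc1)n1ccnc1
Why: DMAP-catalysed thioacylation of the hindered equatorial C3 alcohol prepares the Barton–McCombie substrate without forming an alkoxide that could take the silyl group from the neighbouring C18 oxygen.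

Step 17
Reactants: 24 O-[(13S)-15-[(tert-butyldimethylsilyl)oxy]-18-[(tert-butyldiphenylsilyl)oxy]labd-8(17)-en-3β-yl] 1H-imidazole-1-carbothioate
Product: 25 (13S)-15-[(tert-butyldimethylsilyl)oxy]-18-[(tert-butyldiphenylsilyl)oxy]labd-8(17)-ene
Conditions: Bu3SnH (2 equiv), AIBN (cat.), toluene, 110 °C
Reagents that add atoms: none
Why: In the Barton–McCombie deoxygenation the stannyl radical adds to C=S, the secondary C3 radical is released and reduced by Bu3SnH, and no stereocentre is at risk because C3 becomes CH2 and lies far from the C8=C17 alkene.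

Step 18
Reactants: 25 (13S)-15-[(tert-butyldimethylsilyl)oxy]-18-[(tert-butyldiphenylsilyl)oxy]labd-8(17)-ene
Product: 26 (13S)-labd-8(17)-ene-15,18-diol
Conditions: Bu4NF (4 equiv), THF, rt to 50 °C
Reagents that add atoms: none
Why: Fluoride cleaves both silyl ethers through Si–F bond formation (desilylation) and leaves the alkene and the skeleton untouched.

Step 19
Reactants: 26 (13S)-labd-8(17)-ene-15,18-diol
Product: 27 (13S)-labd-8(17)-ene-15,18-dial
Conditions: Dess–Martin periodinane (3 equiv), CH2Cl2, rt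
Reagents that add atoms: none
Why: Dess–Martin oxidation converts both primary alcohols, including the neopentyl C18 one, into aldehydes that have no epimerisable α-stereocentre.

Step 20
Reactants: 27 (13S)-labd-8(17)-ene-15,18-dial
Product: 28 (13S)-labd-8(17)-ene-15,18-dioic acid
Conditions: NaClO2, NaH2PO4, 2-methylbut-2-ene, tBuOH/H2O, rt
Reagents that add atoms: sodium chlorite [Na+].[O-]Cl=O
Why: Pinnick oxidation converts both aldehydes into acids while 2-methylbut-2-ene traps HOCl, so the C8=C17 alkene should survive.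

Step 21
Reactants: 28 (13S)-labd-8(17)-ene-15,18-dioic acid
Product: 29 dimethyl (13S)-labd-8(17)-ene-15,18-dioate
Conditions: Me3SiCHN2, toluene/MeOH, 0 °C to rt
Reagents that add atoms: (trimethylsilyl)diazomethane C[Si](C)(C)C=[N+]=[N-]
Why: O-Methylation by (trimethylsilyl)diazomethane proceeds by proton transfer and alkylation of the carboxylate oxygen, so the hindered C18 acid is esterified as readily as the C15 acid.

Step 22
Reactants: 29 dimethyl (13S)-labd-8(17)-ene-15,18-dioate
Product: 30 (13S)-18-methoxy-18-oxolabd-8(17)-en-15-oic acid (CNP0135192.1)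
Conditions: LiOH (3 equiv), THF/MeOH/H2O, rt; then 1 M HCl
Reagents that add atoms: lithium hydroxide [Li+].[OH-]
Why: Saponification (acyl–oxygen cleavage by hydroxide) is far faster at the unhindered C15 ester than at the C18 ester on the quaternary C4, so hydrolysis at room temperature should stop at the mono-acid.

**Compound list**

1 | 4-pentyn-1-ol | C#CCCCO | starting material
2 | (E)-alkenyl(dimethyl)alane with O–AlMe2 alkoxide | C[Al](C)/C=C(\C)CCCO[Al](C)C | intermediate
3 | (4E)-5-iodo-4-methylpent-4-en-1-ol | OCCC/C(C)=C/I | intermediate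
4 | (4E)-5-iodo-4-methylpent-4-enal | O=CCC/C(C)=C/I | intermediate
5 | ethyl (2E,6E)-7-iodo-2,6-dimethylhepta-2,6-dienoate | CCOC(=O)/C(C)=C/CC/C(C)=C/I | intermediate
6 | (2E,6E)-7-iodo-2,6-dimethylhepta-2,6-dien-1-ol | OC/C(C)=C/CC/C(C)=C/I | intermediate
7 | [(2S,3S)-3-[(3E)-4-iodo-3-methylbut-3-en-1-yl]-2-methyloxiran-2-yl]methanol | OC[C@]1(C)O[C@H]1CC/C(C)=C/I | intermediate
8 | tert-butyl{[(2S,3S)-3-[(3E)-4-iodo-3-methylbut-3-en-1-yl]-2-methyloxiran-2-yl]methoxy}diphenylsilane | CC(C)(C)[Si](c1ccccc1)(c1ccccc1)OC[C@]1(C)O[C@H]1CC/C(C)=C/I | intermediate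
9 | (ethoxycarbonylmethylene)triphenylphosphorane | CCOC(=O)C=P(c1ccccc1)(c1ccccc1)c1ccccc1 | starting material
10 | (iodomethyl)trimethylsilane | C[Si](C)(C)CI | starting material
11 | [1-ethoxy-1-oxo-3-(trimethylsilyl)propan-2-yl]triphenylphosphonium iodide | CCOC(=O)C(C[Si](C)(C)C)[P+](c1ccccc1)(c1ccccc1)c1ccccc1.[I-] | intermediate
12 | ethyl 3-(trimethylsilyl)-2-(triphenyl-λ5-phosphanylidene)propanoate | CCOC(=O)C(C[Si](C)(C)C)=P(c1ccccc1)(c1ccccc1)c1ccccc1 | intermediate
13 | (S)-citronellol | C[C@@H](CCC=C(C)C)CCO | starting material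
14 | tert-butyl{[(3S)-3,7-dimethyloct-6-en-1-yl]oxy}dimethylsilane | CC(C)=CCC[C@H](C)CCO[Si](C)(C)C(C)(C)C | intermediate
15 | secondary ozonide (1,2,4-trioxolane) of 14 | CC1(C)OOC(CC[C@H](C)CCO[Si](C)(C)C(C)(C)C)O1 | intermediate
16 | (4S)-6-[(tert-butyldimethylsilyl)oxy]-4-methylhexanal | O=CCC[C@H](C)CCO[Si](C)(C)C(C)(C)C | intermediate
17 | ethyl (2Z,6S)-8-[(tert-butyldimethylsilyl)oxy]-6-methyl-2-[(trimethylsilyl)methyl]oct-2-enoate | CCOC(=O)/C(C[Si](C)(C)C)=C/CC[C@H](C)CCO[Si](C)(C)C(C)(C)C | intermediate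
18 | (2Z,6S)-8-[(tert-butyldimethylsilyl)oxy]-6-methyl-2-[(trimethylsilyl)methyl]oct-2-en-1-ol | OC/C(C[Si](C)(C)C)=C/CC[C@H](C)CCO[Si](C)(C)C(C)(C)C | intermediate
19 | (2Z,6S)-8-[(tert-butyldimethylsilyl)oxy]-6-methyl-2-[(trimethylsilyl)methyl]oct-2-enal | O=C/C(C[Si](C)(C)C)=C/CC[C@H](C)CCO[Si](C)(C)C(C)(C)C | intermediate
20 | tert-butyldimethyl{[(3S,6Z)-3-methyl-7-[(trimethylsilyl)methyl]nona-6,8-dien-1-yl]oxy}silane | C=C/C(C[Si](C)(C)C)=C/CC[C@H](C)CCO[Si](C)(C)C(C)(C)C | intermediate
21 | 9-[(3Z,7S)-9-[(tert-butyldimethylsilyl)oxy]-7-methyl-3-[(trimethylsilyl)methyl]non-3-en-1-yl]-9-borabicyclo[3.3.1]nonane | C1CC2CCCC(C1)B2CC/C(C[Si](C)(C)C)=C/CC[C@H](C)CCO[Si](C)(C)C(C)(C)C | intermediate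
22 | tert-butyl{[(2S,3S)-3-[(3E,7Z,11S)-13-[(tert-butyldimethylsilyl)oxy]-3,11-dimethyl-7-[(trimethylsilyl)methyl]trideca-3,7-dien-1-yl]-2-methyloxiran-2-yl]methoxy}diphenylsilane | CC(C)(C)[Si](c1ccccc1)(c1ccccc1)OC[C@]1(C)O[C@H]1CC/C(C)=C/CC/C(C[Si](C)(C)C)=C/CC[C@H](C)CCO[Si](C)(C)C(C)(C)C | intermediate
23 | (13S)-15-[(tert-butyldimethylsilyl)oxy]-18-[(tert-butyldiphenylsilyl)oxy]labd-8(17)-en-3β-ol | C=C1CC[C@@H]2[C@](C)(CC[C@H](O)[C@@]2(C)CO[Si](c3ccccc3)(c3ccccc3)C(C)(C)C)[C@H]1CC[C@H](C)CCO[Si](C)(C)C(C)(C)C | intermediate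
24 | O-[(13S)-15-[(tert-butyldimethylsilyl)oxy]-18-[(tert-butyldiphenylsilyl)oxy]labd-8(17)-en-3β-yl] 1H-imidazole-1-carbothioate | C=C1CC[C@@H]2[C@](C)(CC[C@H](OC(=S)n3ccnc3)[C@@]2(C)CO[Si](c3ccccc3)(c3ccccc3)C(C)(C)C)[C@H]1CC[C@H](C)CCO[Si](C)(C)C(C)(C)C | intermediate
25 | (13S)-15-[(tert-butyldimethylsilyl)oxy]-18-[(tert-butyldiphenylsilyl)oxy]labd-8(17)-ene | C=C1CC[C@@H]2[C@](C)(CCC[C@@]2(C)CO[Si](c3ccccc3)(c3ccccc3)C(C)(C)C)[C@H]1CC[C@H](C)CCO[Si](C)(C)C(C)(C)C | intermediate
26 | (13S)-labd-8(17)-ene-15,18-diol | C=C1CC[C@@H]2[C@](C)(CCC[C@@]2(C)CO)[C@H]1CC[C@H](C)CCO | intermediate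
27 | (13S)-labd-8(17)-ene-15,18-dial | C=C1CC[C@@H]2[C@](C)(CCC[C@@]2(C)C=O)[C@H]1CC[C@H](C)CC=O | intermediate
28 | (13S)-labd-8(17)-ene-15,18-dioic acid | C=C1CC[C@@H]2[C@](C)(CCC[C@@]2(C)C(=O)O)[C@H]1CC[C@H](C)CC(=O)O | intermediate
29 | dimethyl (13S)-labd-8(17)-ene-15,18-dioate | C=C1CC[C@@H]2[C@](C)(CCC[C@@]2(C)C(=O)OC)[C@H]1CC[C@H](C)CC(=O)OC | intermediate
30 | (13S)-18-methoxy-18-oxolabd-8(17)-en-15-oic acid (CNP0135192.1) | C=C1CC[C@@H]2[C@](C)(CCC[C@@]2(C)C(=O)OC)[C@H]1CC[C@H](C)CC(=O)O | target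

**Step count and risks**

Total step count: 22 steps. Longest linear sequence: 15 steps (from (S)-citronellol 13 through steps 8–22, or equally from 4-pentyn-1-ol 1 through steps 1–6 and 14–22).

Steps most likely to fail:

1. Step 15 (key step). Heterolysis of the C4–O bond is slowed by the silyloxymethyl group on C4, so the Lewis acid may induce a 1,2-shift of the epoxide, or the cascade may stop after ring A by proton loss from C10. The fallback opens the epoxide by a radical and not a cationic path and needs no silicon on C17.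
   - It sets out from aldehyde 16. Wittig olefination with ethyl 2-(triphenylphosphoranylidene)propanoate should give ethyl (2E,6S)-8-[(tert-butyldimethylsilyl)oxy]-2,6-dimethyloct-2-enoate F1.
   - Reduction with iBu2AlH gives (2E,6S)-8-[(tert-butyldimethylsilyl)oxy]-2,6-dimethyloct-2-en-1-ol F2, MnO2 oxidation gives (2E,6S)-8-[(tert-butyldimethylsilyl)oxy]-2,6-dimethyloct-2-enal F3, and methylenation with Ph3P=CH2 gives tert-butyldimethyl{[(3S,6E)-3,7-dimethylnona-6,8-dien-1-yl]oxy}silane F4.
   - Hydroboration with 9-BBN gives 9-[(3E,7S)-9-[(tert-butyldimethylsilyl)oxy]-3,7-dimethylnon-3-en-1-yl]-9-borabicyclo[3.3.1]nonane F5, which is coupled with vinyl iodide 8 under the conditions of step 14 to tert-butyl{[(2S,3S)-3-[(3E,7E,11S)-13-[(tert-butyldimethylsilyl)oxy]-3,7,11-trimethyltrideca-3,7-dien-1-yl]-2-methyloxiran-2-yl]methoxy}diphenylsilane F6.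
   - Cp2TiCl (trivalent titanium, made from Cp2TiCl2 and Mn dust in THF) opens the epoxide homolytically at C4. The tertiary radical closes rings A and B by two 6-endo additions, the C8 radical is trapped by a second Cp2TiCl and loses Cp2Ti(H)Cl toward C17, and aqueous work-up returns to 23.
   - In this variant C4 is set by the chair preference for the larger silyloxymethyl group in the equatorial position and not by inversion, so a C4 epimer may have to be separated at 23.

2. Step 14. Hydroboration of the conjugated diene may not stay at the terminal vinyl group, or transmetalation of the alkylborane may be outrun by its protodeboronation, leaving vinyl iodide 8 unconverted. The fallback isolates the hydroboration product and changes the organometallic partner.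
   - It sets out from diene 20. Hydroboration with 9-BBN followed by NaOH/H2O2 should give (3Z,7S)-9-[(tert-butyldimethylsilyl)oxy]-7-methyl-3-[(trimethylsilyl)methyl]non-3-en-1-ol F7, which is purified at this point.
   - Iodination with I2, PPh3 and imidazole gives tert-butyl{[(3S,6Z)-9-iodo-3-methyl-7-[(trimethylsilyl)methyl]non-6-en-1-yl]oxy}dimethylsilane F8.
   - Zinc insertion (Zn dust, LiCl, THF) gives iodo[(3Z,7S)-9-[(tert-butyldimethylsilyl)oxy]-7-methyl-3-[(trimethylsilyl)methyl]non-3-en-1-yl]zinc F9, and Negishi coupling with 8 (PdCl2(dppf), THF, rt) returns to 22.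

3. Step 10. Geometric selectivity may be insufficient, and the isomer with the ester cis to the chain would later deliver the C9 epimer. The fallback sets the geometry by a chelate-controlled addition and not by an olefination.
   - It sets out from aldehyde 16. Ohira–Bestmann homologation (dimethyl (1-diazo-2-oxopropyl)phosphonate, K2CO3, MeOH) should give tert-butyldimethyl{[(3S)-3-methylhept-6-yn-1-yl]oxy}silane F10.
   - Deprotonation with n-BuLi and addition to paraformaldehyde gives (6S)-8-[(tert-butyldimethylsilyl)oxy]-6-methyloct-2-yn-1-ol F11.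
   - Copper-catalysed anti-carbomagnesiation with Me3SiCH2MgCl (CuI 10 mol %, THF, reflux) places the silylmethyl group on C8 and magnesium on C9 in the five-membered cyclic alkenylmagnesium alkoxide F12. Protonation then puts hydrogen on C9 anti to the new carbon and returns to allylic alcohol 18 as a single geometric isomer.

**Further compounds**

F1 | step 15 | ethyl (2E,6S)-8-[(tert-butyldimethylsilyl)oxy]-2,6-dimethyloct-2-enoate | CCOC(=O)/C(C)=C/CC[C@H](C)CCO[Si](C)(C)C(C)(C)C
F2 | step 15 | (2E,6S)-8-[(tert-butyldimethylsilyl)oxy]-2,6-dimethyloct-2-en-1-ol | OC/C(C)=C/CC[C@H](C)CCO[Si](C)(C)C(C)(C)C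
F3 | step 15 | (2E,6S)-8-[(tert-butyldimethylsilyl)oxy]-2,6-dimethyloct-2-enal | O=C/C(C)=C/CC[C@H](C)CCO[Si](C)(C)C(C)(C)C
F4 | step 15 | tert-butyldimethyl{[(3S,6E)-3,7-dimethylnona-6,8-dien-1-yl]oxy}silane | C=C/C(C)=C/CC[C@H](C)CCO[Si](C)(C)C(C)(C)C
F5 | step 15 | 9-[(3E,7S)-9-[(tert-butyldimethylsilyl)oxy]-3,7-dimethylnon-3-en-1-yl]-9-borabicyclo[3.3.1]nonane | C1CC2CCCC(C1)B2CC/C(C)=C/CC[C@H](C)CCO[Si](C)(C)C(C)(C)C
F6 | step 15 | tert-butyl{[(2S,3S)-3-[(3E,7E,11S)-13-[(tert-butyldimethylsilyl)oxy]-3,7,11-trimethyltrideca-3,7-dien-1-yl]-2-methyloxiran-2-yl]methoxy}diphenylsilane | CC(C)(C)[Si](c1ccccc1)(c1ccccc1)OC[C@]1(C)O[C@H]1CC/C(C)=C/CC/C(C)=C/CC[C@H](C)CCO[Si](C)(C)C(C)(C)C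
F7 | step 14 | (3Z,7S)-9-[(tert-butyldimethylsilyl)oxy]-7-methyl-3-[(trimethylsilyl)methyl]non-3-en-1-ol | OCC/C(C[Si](C)(C)C)=C/CC[C@H](C)CCO[Si](C)(C)C(C)(C)C
F8 | step 14 | tert-butyl{[(3S,6Z)-9-iodo-3-methyl-7-[(trimethylsilyl)methyl]non-6-en-1-yl]oxy}dimethylsilane | ICC/C(C[Si](C)(C)C)=C/CC[C@H](C)CCO[Si](C)(C)C(C)(C)C
F9 | step 14 | iodo[(3Z,7S)-9-[(tert-butyldimethylsilyl)oxy]-7-methyl-3-[(trimethylsilyl)methyl]non-3-en-1-yl]zinc | I[Zn]CC/C(C[Si](C)(C)C)=C/CC[C@H](C)CCO[Si](C)(C)C(C)(C)C
F10 | step 10 | tert-butyldimethyl{[(3S)-3-methylhept-6-yn-1-yl]oxy}silane | C#CCC[C@H](C)CCO[Si](C)(C)C(C)(C)C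
F11 | step 10 | (6S)-8-[(tert-butyldimethylsilyl)oxy]-6-methyloct-2-yn-1-ol | OCC#CCC[C@H](C)CCO[Si](C)(C)C(C)(C)C
F12 | step 10 | cyclic alkenylmagnesium alkoxide (2,5-dihydro-1,2-oxamagnesole) from F11 | C[Si](C)(C)CC1=C(CC[C@H](C)CCO[Si](C)(C)C(C)(C)C)[Mg]OC1
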